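**Plan**
Retrosynthetic cuts, in order: the two O-benzyl bonds that mask ring A; both C-CH3 bonds at the quaternary carbon of ring B; the bridge bond CH2-C(ring B); then, on ring A, the C-CH2 bond, the O-CH3 bond and the aryl-butyryl bond, and on ring B the aryl-propionyl bond.
Enabling feature: in ring B the C(CH3)2 carbon sits between the ring C=O and the enol carbon C(OH) next to the bridge carbon. Ring B is therefore the dearomatised form of a 3-substituted propionylphloroglucinol with a single ring CH.
Forward: no ring is built, since both carbocycles are bought as phenols. Ring A (from 2,4,6-trihydroxytoluene) is butyrylated, differentiated at oxygen (2 x Bn, 1 x Me), formylated and reduced to a benzylic alcohol.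
That alcohol alkylates propionylphloroglucinol (from phloroglucinol). Ring B is then gem-dimethylated, and hydrogenolysis frees ring A.
Stereochemistry: the target has no stereocentre and no configurable double bond, so nothing has to be set.

Key step: step 8

Remark: the quaternary carbon carries two identical methyl groups, so the target is achiral and the request for one enantiomer is met trivially. Ring B is written throughout in the enol form of the target SMILES, one of several rapidly equilibrating tautomers.

Step 1
Reactants: 1 2,4,6-trihydroxytoluene; 2 butyryl chloride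
Product: 3 1-(2,4,6-trihydroxy-3-methylphenyl)butan-1-one
Conditions: AlCl3 (3.5 equiv), CH2Cl2/PhNO2, 0 °C to 45 °C; then ice/aq HCl
Reagents that add atoms: butyryl chloride (2), CCCC(=O)Cl
Why: Friedel-Crafts acylation of a phloroglucinol, in which the two open ring positions of 1 are equivalent and the chelated ketone deactivates the ring, so the reaction should stop after one butyryl group.

Step 2
Reactants: 3 1-(2,4,6-trihydroxy-3-methylphenyl)butan-1-one
Product: 4 1-[4,6-bis(benzyloxy)-2-hydroxy-3-methylphenyl]butan-1-one
Conditions: BnBr (2.1 equiv), K2CO3 (2.2 equiv), DMF, rt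
Reagents that add atoms: benzyl bromide, BrCc1ccccc1
Why: Williamson ether synthesis under weak base, in which the unchelated, most acidic 4-OH reacts first and the 6-OH beside the ring CH is more accessible than the 2-OH wedged between ketone and methyl, so the 2-OH should remain as the hydrogen-bonded phenol, as is usual for 3-methylphloroacylophenones.

Step 3
Reactants: 4 1-[4,6-bis(benzyloxy)-2-hydroxy-3-methylphenyl]butan-1-one; 5 iodomethane
Product: 6 1-[4,6-bis(benzyloxy)-2-methoxy-3-methylphenyl]butan-1-one
Conditions: MeI (3 equiv), K2CO3 (3 equiv), DMF, 40 °C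
Reagents that add atoms: iodomethane (5), CI
Why: Williamson O-methylation of the last, chelated phenol, which needs only a polar aprotic solvent, an excess of the small electrophile and gentle heating, while carbonate is too weak to enolise the ketone.

Step 4
Reactants: 6 1-[4,6-bis(benzyloxy)-2-methoxy-3-methylphenyl]butan-1-one
Product: 8 2,6-bis(benzyloxy)-3-butanoyl-4-methoxy-5-methylbenzaldehyde, via aryl iminium chloride 7 (not isolated)
Conditions: POCl3 (2 equiv), DMF, 0 °C to 40 °C; then H2O, 40 °C
Reagents that add atoms: N,N-dimethylformamide, CN(C)C=O (formyl carbon); water, O (aldehyde oxygen); phosphoryl chloride, O=P(Cl)(Cl)Cl (only the chloride counter-ion of 7)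
Why: Vilsmeier-Haack formylation, in which the last ring CH is ortho, ortho and para to three alkoxy groups and the ketone, twisted out of plane by its two ortho substituents, withdraws only inductively, so the chloroiminium ion should attack the ring below the temperature at which aryl alkyl ketones are chloroformylated.

Step 5
Reactants: 8 2,6-bis(benzyloxy)-3-butanoyl-4-methoxy-5-methylbenzaldehyde
Product: 9 1-[2,4-bis(benzyloxy)-3-(hydroxymethyl)-6-methoxy-5-methylphenyl]butan-1-one
Conditions: NaBH4 (0.5 equiv), THF/MeOH, -20 °C to 0 °C; then H2O
Reagents that add atoms: none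
Why: Chemoselective borohydride reduction, in which an aldehyde reacts far faster than a di-ortho-substituted aryl alkyl ketone, so a limited charge of hydride at low temperature should touch only the formyl group.

Step 6
Reactants: 10 phloroglucinol; 11 propionyl chloride
Product: 12 1-(2,4,6-trihydroxyphenyl)propan-1-one
Conditions: AlCl3 (3.5 equiv), CH2Cl2/PhNO2, 0 °C to 45 °C; then ice/aq HCl
Reagents that add atoms: propionyl chloride (11), CCC(=O)Cl
Why: Friedel-Crafts acylation of phloroglucinol, whose three ring CH are equivalent and whose first acyl group deactivates the product towards a second acylation.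

Step 7
Reactants: 9 1-[2,4-bis(benzyloxy)-3-(hydroxymethyl)-6-methoxy-5-methylphenyl]butan-1-one; 12 1-(2,4,6-trihydroxyphenyl)propan-1-one
Product: 13 1-[2,4-bis(benzyloxy)-6-methoxy-5-methyl-3-[(2,4,6-trihydroxy-3-propanoylphenyl)methyl]phenyl]butan-1-one
Conditions: 12 (3 equiv), BF3·OEt2 (0.3 equiv), dioxane, rt, slow addition of 9
Reagents that add atoms: none
Why: Lewis-acid-catalysed Friedel-Crafts benzylation with a benzylic alcohol, in which 9 ionises easily to a cation stabilised by two ortho and one para alkoxy groups and is captured at one of the two equivalent, strongly nucleophilic ring CH of 12, while the excess of 12 and the slow addition hold back a second benzylation.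

Step 8
Reactants: 13 1-[2,4-bis(benzyloxy)-6-methoxy-5-methyl-3-[(2,4,6-trihydroxy-3-propanoylphenyl)methyl]phenyl]butan-1-one; 5 iodomethane
Product: 15 4-{[2,6-bis(benzyloxy)-3-butanoyl-4-methoxy-5-methylphenyl]methyl}-3,5-dihydroxy-6,6-dimethyl-2-propanoylcyclohexa-2,4-dien-1-one, via ring-B monomethyl arene 14 (not isolated)
Conditions: NaOMe (4 equiv), MeI (2.2 equiv, two portions), MeOH, 0 °C to rt; then 1 M HCl
Reagents that add atoms: iodomethane (5), CI (two equivalents)
Why: Methoxide turns ring B of 13 into its polyanionic phenolate, and the only ring-B carbon that still bears hydrogen displaces iodide from 5 by SN2; tautomerisation then gives the still aromatic C-methyl compound 14. A second SN2 at the same carbon makes it quaternary, so the ring can no longer rearomatise and should rest as the enolised 2-acylcyclohexane-1,3,5-trione of 15. The reaction type is the alkylative dearomatisation of acylphloroglucinols with alkoxide and iodomethane, the classical entry to acylfilicinic acids. No ring is closed and no stereocentre arises, because the new quaternary carbon carries two identical methyl groups. The step needs carbon over oxygen alkylation, which the hydrogen-bonding methanol medium and the soft electrophile favour, and it needs the open carbon over the bridge carbon, which the bulky aryl-methyl group with its two flanking benzyloxy substituents and the limit of about two equivalents of 5 should secure. Ring A has no free phenol and no ring hydrogen, so it can neither be methylated nor act as donor or leaving group in a base-induced scission of the methylene bridge.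

Step 9
Reactants: 15 4-{[2,6-bis(benzyloxy)-3-butanoyl-4-methoxy-5-methylphenyl]methyl}-3,5-dihydroxy-6,6-dimethyl-2-propanoylcyclohexa-2,4-dien-1-one
Product: 16 aspidin PB
Conditions: H2 (1 atm), 10% Pd/C, EtOAc, rt
Reagents that add atoms: none
Why: Catalytic hydrogenolysis of aryl benzyl ethers under neutral conditions, which should leave the aryl ketone, the enolised triketone and the bridge C-C bonds untouched and avoids the base or heat that could scramble the bridge once ring A is a free phenol.

**Compound list**
1 | 2,4,6-trihydroxytoluene | Cc1c(O)cc(O)cc1O | starting material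
2 | butyryl chloride | CCCC(=O)Cl | starting material
3 | 1-(2,4,6-trihydroxy-3-methylphenyl)butan-1-one | CCCC(=O)c1c(O)cc(O)c(C)c1O | intermediate
4 | 1-[4,6-bis(benzyloxy)-2-hydroxy-3-methylphenyl]butan-1-one | CCCC(=O)c1c(OCc2ccccc2)cc(OCc2ccccc2)c(C)c1O | intermediate
5 | iodomethane | CI | starting material
6 | 1-[4,6-bis(benzyloxy)-2-methoxy-3-methylphenyl]butan-1-one | CCCC(=O)c1c(OCc2ccccc2)cc(OCc2ccccc2)c(C)c1OC | intermediate
7 | N-{[2,6-bis(benzyloxy)-3-butanoyl-4-methoxy-5-methylphenyl]methylidene}-N-methylmethanaminium chloride (not isolated) | CCCC(=O)c1c(OCc2ccccc2)c(C=[N+](C)C)c(OCc2ccccc2)c(C)c1OC.[Cl-] | intermediate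
8 | 2,6-bis(benzyloxy)-3-butanoyl-4-methoxy-5-methylbenzaldehyde | CCCC(=O)c1c(OCc2ccccc2)c(C=O)c(OCc2ccccc2)c(C)c1OC | intermediate
9 | 1-[2,4-bis(benzyloxy)-3-(hydroxymethyl)-6-methoxy-5-methylphenyl]butan-1-one | CCCC(=O)c1c(OCc2ccccc2)c(CO)c(OCc2ccccc2)c(C)c1OC | intermediate
10 | phloroglucinol | Oc1cc(O)cc(O)c1 | starting material
11 | propionyl chloride | CCC(=O)Cl | starting material
12 | 1-(2,4,6-trihydroxyphenyl)propan-1-one | CCC(=O)c1c(O)cc(O)cc1O | intermediate
13 | 1-[2,4-bis(benzyloxy)-6-methoxy-5-methyl-3-[(2,4,6-trihydroxy-3-propanoylphenyl)methyl]phenyl]butan-1-one | CCCC(=O)c1c(OCc2ccccc2)c(Cc2c(O)cc(O)c(C(=O)CC)c2O)c(OCc2ccccc2)c(C)c1OC | intermediate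
14 | 1-[2,4-bis(benzyloxy)-6-methoxy-5-methyl-3-[(2,4,6-trihydroxy-3-methyl-5-propanoylphenyl)methyl]phenyl]butan-1-one (not isolated) | CCCC(=O)c1c(OCc2ccccc2)c(Cc2c(O)c(C)c(O)c(C(=O)CC)c2O)c(OCc2ccccc2)c(C)c1OC | intermediate
15 | 4-{[2,6-bis(benzyloxy)-3-butanoyl-4-methoxy-5-methylphenyl]methyl}-3,5-dihydroxy-6,6-dimethyl-2-propanoylcyclohexa-2,4-dien-1-one (ring-A bis-benzyl ether of aspidin PB) | CCCC(=O)c1c(OCc2ccccc2)c(CC2=C(O)C(C)(C)C(=O)C(C(=O)CC)=C2O)c(OCc2ccccc2)c(C)c1OC | intermediate
16 | aspidin PB, 4-[(3-butanoyl-2,6-dihydroxy-4-methoxy-5-methylphenyl)methyl]-3,5-dihydroxy-6,6-dimethyl-2-propanoylcyclohexa-2,4-dien-1-one (achiral) | CCCC(=O)c1c(O)c(CC2=C(O)C(C)(C)C(=O)C(C(=O)CC)=C2O)c(O)c(C)c1OC | target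

**Step count**
Total step count: 9.
Longest linear sequence: 8 (steps 1 to 5, then 7, 8 and 9, from 2,4,6-trihydroxytoluene).

**Steps most likely to fail**

(a) The gem-dimethylation, step 8.
- What may go wrong: the ambident ring-B anion may be methylated at oxygen, at the bridge-bearing carbon, or a third time once the quaternary carbon is in place. Stopping cleanly after two alkylations may be difficult.
- Fallback: dearomatise before the rings are joined. Setting out from 12, NaOMe/MeI in MeOH acts on the parent acylphloroglucinol. There both open carbons are equivalent and no bridge carbon competes, so this should give propionylfilicinic acid F1.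
- The one remaining ring CH of F1, the nucleophilic carbon of a vinylogous acid, is then benzylated with alcohol 9 under BF3·OEt2 catalysis in dioxane. This comes back to the route at 15.

(b) The ring union, step 7.
- What may go wrong: the readily ionised alcohol may condense with itself, ring B may be benzylated twice or at oxygen, and the acid may reverse the newly formed bridge bond by ipso-protonation of the electron-rich ring A.
- Fallback: change from a cationic to an anionic C-alkylation. Setting out from 9, MsCl/Et3N in CH2Cl2 at -20 °C should give the benzylic chloride F2, which is used at once.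
- F2 is added to the potassium phenolate of 12 (KOH, aqueous MeOH, 0 °C). This is the classical basic C-alkylation of acylphloroglucinols with benzylic and allylic halides, and it comes back to the route at 13.

(c) The formylation, step 4.
- What may go wrong: attack at a position flanked by two benzyloxy groups may be sluggish. Forcing the reaction may bring on chloroformylation at the enolisable ketone.
- Fallback: replace electrophilic formylation and reduction by halogenation and cross-coupling. Setting out from 6, NIS with catalytic TFA in MeCN should give the aryl iodide F3.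
- A Stille coupling of F3 with (tributylstannyl)methanol (Pd(PPh3)4, dioxane, 90 °C) installs the hydroxymethyl group directly. This bypasses 8 and comes back to the route at 9.

**Further compounds**
F1 | step 8 | 3,5-dihydroxy-6,6-dimethyl-2-propanoylcyclohexa-2,4-dien-1-one (propionylfilicinic acid) | CCC(=O)C1=C(O)C=C(O)C(C)(C)C1=O
F2 | step 7 | 1-[2,4-bis(benzyloxy)-3-(chloromethyl)-6-methoxy-5-methylphenyl]butan-1-one | CCCC(=O)c1c(OCc2ccccc2)c(CCl)c(OCc2ccccc2)c(C)c1OC
F3 | step 4 | 1-[2,4-bis(benzyloxy)-3-iodo-6-methoxy-5-methylphenyl]butan-1-one | CCCC(=O)c1c(OCc2ccccc2)c(I)c(OCc2ccccc2)c(C)c1OC
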